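**Plan** (labdane numbering, C1–C20)
1. Late cuts: the C6 butanoate, then C13–OH/C14=C15, which come from a 13,14-epoxy-15-iodide made by Sharpless epoxidation of the (13E)-allylic alcohol.
2. Key cut: C4–C5 (ring A) and C10–C9 (ring B) together. C5 lies between the fully substituted C4 and C10 and next to the oxygenated C6, so a cis-5,6-epoxide on a 1,2,2-trimethylcyclopentyl group can shift C4 from C10 to C5; the C10 cation so formed is the one that closes ring B on the C8=C9 alkene.
3. Last cut: C6–C7, by enolate alkylation of methyl ketone 6 with allylic bromide 9 (from methyl geranate).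
4. Forward: cyclopentane block, chain union, C6/C5 oxygenation and epoxide, then ring A (five to six) and ring B in one step, then side chain and ester.
5. Stereochemistry: C6 by reagent-controlled enolate hydroxylation; C5 by chelation-controlled reduction, then inversion in the shift; C10 and C9 in the chair cyclization; C13 by D-(−)-tartrate epoxidation. The racemic ring stereocentre of 6 is erased at C10.

Key step: step 10

Remark: the ring quaternary carbon of 2–6 and 10–17 (later C10) is racemic or epimeric and is written without configuration, because step 10 planarises it and both epimers converge.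
Remark: the route is written for the oxaziridine enantiomer that hydroxylates enolate 12 on the face that gives the (S)-alcohol.
Remark: methyl geranate 7 is taken as the commercial (2E) ester.

**Step 1**
Reactants: 1 2,2-dimethylcyclopentan-1-one
Product: 2 2,2-dimethylcyclopentane-1-carbonitrile (racemic)
Conditions: TosMIC, KOt-Bu, DME, EtOH (1.5 equiv), 0 to 40 °C
Reagents that add atoms: p-toluenesulfonylmethyl isocyanide (TosMIC), [C-]#[N+]CS(=O)(=O)c1ccc(C)cc1
Why: The van Leusen reductive cyanation turns a ketone into the homologous nitrile and should tolerate the α-quaternary carbon; the new stereocentre is racemic and is removed in step 2.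

**Step 2**
Reactants: 2 2,2-dimethylcyclopentane-1-carbonitrile
Product: 4 1,2,2-trimethylcyclopentane-1-carbonitrile (racemic), via lithiated nitrile 3 (not isolated)
Conditions: LiN(i-Pr)2, THF, −78 °C; MeI, −78 to 0 °C
Reagents that add atoms: iodomethane, CI
Why: SN2 methylation of the nitrile-stabilised carbanion builds the quaternary carbon (later C10) next to the gem-dimethyl carbon (later C4), as a racemate that step 10 makes irrelevant.

**Step 3**
Reactants: 4 1,2,2-trimethylcyclopentane-1-carbonitrile
Product: 6 1-(1,2,2-trimethylcyclopentyl)ethan-1-one (racemic), via lithium ketimide 5 (not isolated)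
Conditions: MeLi, Et2O, 0 °C to reflux; then 2 M aq. HCl, 40 °C
Reagents that add atoms: methyllithium, [Li]C; water, O
Why: Organolithium addition to a hindered nitrile stops at the N-lithio ketimine, and acid hydrolysis then gives the methyl ketone (C5 carbonyl, C6 methyl).

**Step 4**
Reactants: 7 methyl geranate [methyl (2E)-3,7-dimethylocta-2,6-dienoate]
Product: 8 methyl (2E,6E)-8-hydroxy-3,7-dimethylocta-2,6-dienoate
Conditions: SeO2 (0.3 equiv), t-BuOOH, salicylic acid (cat.), CH2Cl2, 25 °C
Reagents that add atoms: tert-butyl hydroperoxide, CC(C)(C)OO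
Why: SeO2-catalysed allylic oxidation (ene reaction, then [2,3] shift) should hydroxylate the (E)-methyl group of the electron-rich trisubstituted alkene and leave the conjugated alkene alone.

**Step 5**
Reactants: 8 methyl (2E,6E)-8-hydroxy-3,7-dimethylocta-2,6-dienoate
Product: 9 methyl (2E,6E)-8-bromo-3,7-dimethylocta-2,6-dienoate
Conditions: CBr4, PPh3, CH2Cl2, 0 °C
Reagents that add atoms: carbon tetrabromide, BrC(Br)(Br)Br
Why: The Appel reaction converts the primary allylic alcohol into the bromide without allylic transposition or loss of alkene geometry.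

**Step 6**
Reactants: 6 1-(1,2,2-trimethylcyclopentyl)ethan-1-one; 9 methyl (2E,6E)-8-bromo-3,7-dimethylocta-2,6-dienoate
Product: 11 methyl (2E,6E)-3,7-dimethyl-10-oxo-10-(1,2,2-trimethylcyclopentyl)deca-2,6-dienoate (racemic), via lithium enolate 10 (not isolated)
Conditions: LiN(i-Pr)2, THF, −78 °C; then 9, DMPU, −78 to −20 °C
Reagents that add atoms: none
Why: The ketone can enolise only toward its methyl group, and SN2 C-alkylation of this lithium enolate by the primary allylic bromide forms the C6–C7 bond.

**Step 7**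
Reactants: 11 methyl (2E,6E)-3,7-dimethyl-10-oxo-10-(1,2,2-trimethylcyclopentyl)deca-2,6-dienoate
Product: 13 methyl (2E,6E,9S)-9-hydroxy-3,7-dimethyl-10-oxo-10-(1,2,2-trimethylcyclopentyl)deca-2,6-dienoate (two epimers at the ring carbon), via sodium enolate 12 (not isolated)
Conditions: NaN(SiMe3)2 (1.1 equiv), THF, −78 °C; (camphorylsulfonyl)oxaziridine (the enantiomer that furnishes (9S)-13), −78 to −50 °C; aq. NH4Cl
Reagents that add atoms: (camphorylsulfonyl)oxaziridine (drawn without its configuration), O=S1(=O)CC23CCC(C2(C)C)CC34ON14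
Why: Enolate hydroxylation with an enantiopure N-sulfonyloxaziridine (Davis oxidation) transfers oxygen to one face of the Z-enolate, the only enolate that can form, and so sets C6 (S) under reagent control.

**Step 8**
Reactants: 13 methyl (2E,6E,9S)-9-hydroxy-3,7-dimethyl-10-oxo-10-(1,2,2-trimethylcyclopentyl)deca-2,6-dienoate
Product: 14 methyl (2E,6E,9S,10R)-9,10-dihydroxy-3,7-dimethyl-10-(1,2,2-trimethylcyclopentyl)deca-2,6-dienoate (anti-diol)
Conditions: Zn(BH4)2, Et2O, −20 to 0 °C; aq. NH4Cl
Reagents that add atoms: none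
Why: In this chelation-controlled reduction zinc bridges the hydroxyl and carbonyl oxygens and hydride adds from the side of the C6 hydrogen, which should give the anti (erythro) diol and set C5, with the enoate untouched.

**Step 9**
Reactants: 14 methyl (2E,6E,9S,10R)-9,10-dihydroxy-3,7-dimethyl-10-(1,2,2-trimethylcyclopentyl)deca-2,6-dienoate
Product: 17 methyl (2E,6E)-3,7-dimethyl-8-[(2S,3R)-3-(1,2,2-trimethylcyclopentyl)oxiran-2-yl]octa-2,6-dienoate (cis-epoxide), via cyclic orthoacetate 15 (not isolated), via bromo acetate 16 (not isolated)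
Conditions: MeC(OMe)3, pyridinium p-toluenesulfonate (cat.), CH2Cl2, 25 °C; AcBr, CH2Cl2, 0 °C; K2CO3, MeOH, 25 °C
Reagents that add atoms: none
Why: In the orthoester route from a 1,2-diol to its epoxide, bromide opens the acetoxonium ion at the less hindered C6 with inversion and the C5 alkoxide closes the ring with a second inversion, so both configurations are kept and the anti-diol gives the cis-epoxide.

**Step 10**
Reactants: 17 methyl (2E,6E)-3,7-dimethyl-8-[(2S,3R)-3-(1,2,2-trimethylcyclopentyl)oxiran-2-yl]octa-2,6-dienoate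
Product: 19 methyl (13E)-6α-hydroxylabda-7,13-dien-15-oate [(5S,6S,9S,10R)], via ring A cation 18 (not isolated)
Conditions: MeAlCl2 (2.2 equiv, hexanes), CH2Cl2, −78 to −40 °C; then aq. potassium sodium tartrate
Reagents that add atoms: none
Why: Proposed new method: MeAlCl2 binds the epoxide oxygen and the C5–O bond breaks while the anti-periplanar C10–C4 ring bond migrates from C10 to C5 (Wagner–Meerwein 1,2-shift, inversion at C5), which enlarges the cyclopentane to the tertiary ring A cation 18 at C10 and leaves O6 as an aluminium alkoxide with C6 untouched; the C8=C9 alkene then captures C10 and the C8 cation loses H7 to the Al–Me group as methane. The closest known reaction types are the Lewis-acid-promoted epoxide-initiated cation–olefin cyclization and the solvolytic ring enlargement of cyclopentylcarbinyl sulfonates next to a quaternary carbon (C-nor-D-homo steroid rearrangement); here the epoxide carbon is only secondary, so ionization is expected to rely on the σ-assistance of the migrating bond. Ring A arises by one-carbon ring enlargement (five to six, C5 inserted between C10 and C4), and ring B closes by 6-endo-trig attack of C9 on the C10 cation through a chair transition state. C5 is set by the stereospecific shift, C6 is carried over, and C10 and C9 are set in the chair closure by the equatorial O6 and C5 substituents and the E alkene (trans ring fusion, equatorial side chain), while the cyclopentane stereocentre is erased at C10. The step needs migration of C4 rather than C1 or methyl (higher migratory aptitude of the fully substituted carbon), cleavage at C5 rather than C6 (quaternary neighbour), the 7-ene rather than the 8(17)- or 8-ene (the C6 aluminium alkoxide can pass its methyl group to the axial H7 through a six-membered transition state), and a spectator enoate alkene (conjugated and Lewis-acid-bound).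

**Step 11**
Reactants: 19 methyl (13E)-6α-hydroxylabda-7,13-dien-15-oate
Product: 20 (13E)-labda-7,13-diene-6α,15-diol
Conditions: i-Bu2AlH (3.3 equiv), CH2Cl2, −78 °C; aq. potassium sodium tartrate
Reagents that add atoms: none
Why: 1,2-Reduction of the conjugated methyl ester with i-Bu2AlH gives the (E)-allylic alcohol and should not touch the two trisubstituted alkenes.

**Step 12**
Reactants: 20 (13E)-labda-7,13-diene-6α,15-diol
Product: 21 (13R,14R)-13,14-epoxylabd-7-ene-6α,15-diol
Conditions: Ti(OiPr)4 (10 mol %), D-(−)-diethyl tartrate (12 mol %), t-BuOOH (1.2 equiv), 4 Å sieves, CH2Cl2, −25 °C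
Reagents that add atoms: tert-butyl hydroperoxide, CC(C)(C)OO
Why: In the Sharpless asymmetric epoxidation D-(−)-diethyl tartrate delivers oxygen to the face of the (E)-allylic alcohol that gives the (13R,14R)-epoxide (the geraniol (2R,3R) sense), and the primary allylic alcohol should react far faster than the hindered ring allylic alcohol at C6.

**Step 13**
Reactants: 21 (13R,14R)-13,14-epoxylabd-7-ene-6α,15-diol
Product: 22 (13R,14S)-13,14-epoxy-15-iodolabd-7-en-6α-ol (same spatial arrangement as 21)
Conditions: I2, PPh3, imidazole, THF, 0 °C, dark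
Reagents that add atoms: iodine, II
Why: Appel-type iodination with PPh3/I2/imidazole should convert the primary alcohol without opening the epoxide and leave the hindered secondary alcohol.

**Step 14**
Reactants: 22 (13R,14S)-13,14-epoxy-15-iodolabd-7-en-6α-ol
Product: 23 (13R)-labda-7,14-diene-6α,13-diol
Conditions: Zn dust, AcOH (2 equiv), EtOH, 0 to 25 °C
Reagents that add atoms: none
Why: Zinc inserts into the C–I bond and β-elimination opens the epoxide at C14 (reductive fragmentation of a 2,3-epoxy iodide), which gives the tertiary allylic alcohol with the C13–O bond, and hence 13R, untouched.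

**Step 15**
Reactants: 23 (13R)-labda-7,14-diene-6α,13-diol
Product: 24 (13R)-13-hydroxylabda-7,14-dien-6α-yl butanoate (CNP0339102.1)
Conditions: butyric anhydride, DMAP (0.2 equiv), Et3N, CH2Cl2, 0 to 25 °C
Reagents that add atoms: butyric anhydride, CCCC(=O)OC(=O)CCC
Why: DMAP-catalysed acylation should esterify the secondary C6 hydroxyl, while the tertiary allylic C13 hydroxyl is too hindered to react under these conditions.

**Compound list**
1 | 2,2-dimethylcyclopentan-1-one | CC1(C)CCCC1=O | starting material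
2 | 2,2-dimethylcyclopentane-1-carbonitrile (racemic) | N#CC1CCCC1(C)C | intermediate
3 | lithiated nitrile of 2 (N-lithio keteniminate, not isolated) | [Li]N=C=C1CCCC1(C)C | intermediate
4 | 1,2,2-trimethylcyclopentane-1-carbonitrile (racemic) | N#CC1(C)CCCC1(C)C | intermediate
5 | lithium [1-(1,2,2-trimethylcyclopentyl)ethylidene]amide (not isolated) | CC(=N[Li])C1(C)CCCC1(C)C | intermediate
6 | 1-(1,2,2-trimethylcyclopentyl)ethan-1-one (racemic) | CC(=O)C1(C)CCCC1(C)C | intermediate
7 | methyl geranate, methyl (2E)-3,7-dimethylocta-2,6-dienoate | COC(=O)/C=C(\C)CCC=C(C)C | starting material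
8 | methyl (2E,6E)-8-hydroxy-3,7-dimethylocta-2,6-dienoate | COC(=O)/C=C(\C)CC/C=C(\C)CO | intermediate
9 | methyl (2E,6E)-8-bromo-3,7-dimethylocta-2,6-dienoate | COC(=O)/C=C(\C)CC/C=C(\C)CBr | intermediate
10 | lithium 1-(1,2,2-trimethylcyclopentyl)ethen-1-olate (not isolated) | [Li]OC(=C)C1(C)CCCC1(C)C | intermediate
11 | methyl (2E,6E)-3,7-dimethyl-10-oxo-10-(1,2,2-trimethylcyclopentyl)deca-2,6-dienoate (racemic) | COC(=O)/C=C(\C)CC/C=C(\C)CCC(=O)C1(C)CCCC1(C)C | intermediate
12 | sodium (Z)-enolate of 11 (not isolated) | [Na]O/C(=C\C/C(C)=C/CC/C(C)=C/C(=O)OC)C1(C)CCCC1(C)C | intermediate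
13 | methyl (2E,6E,9S)-9-hydroxy-3,7-dimethyl-10-oxo-10-(1,2,2-trimethylcyclopentyl)deca-2,6-dienoate (epimers at the ring carbon) | COC(=O)/C=C(\C)CC/C=C(\C)C[C@H](O)C(=O)C1(C)CCCC1(C)C | intermediate
14 | methyl (2E,6E,9S,10R)-9,10-dihydroxy-3,7-dimethyl-10-(1,2,2-trimethylcyclopentyl)deca-2,6-dienoate (anti-diol) | COC(=O)/C=C(\C)CC/C=C(\C)C[C@H](O)[C@H](O)C1(C)CCCC1(C)C | intermediate
15 | methyl (2E,6E)-8-[(4S,5R)-2-methoxy-2-methyl-5-(1,2,2-trimethylcyclopentyl)-1,3-dioxolan-4-yl]-3,7-dimethylocta-2,6-dienoate (cyclic orthoacetate, not isolated) | COC(=O)/C=C(\C)CC/C=C(\C)C[C@@H]1OC(C)(OC)O[C@@H]1C2(C)CCCC2(C)C | intermediate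
16 | methyl (2E,6E,9R,10R)-10-acetoxy-9-bromo-3,7-dimethyl-10-(1,2,2-trimethylcyclopentyl)deca-2,6-dienoate (not isolated) | COC(=O)/C=C(\C)CC/C=C(\C)C[C@@H](Br)[C@H](OC(C)=O)C1(C)CCCC1(C)C | intermediate
17 | methyl (2E,6E)-3,7-dimethyl-8-[(2S,3R)-3-(1,2,2-trimethylcyclopentyl)oxiran-2-yl]octa-2,6-dienoate (cis-epoxide) | COC(=O)/C=C(\C)CC/C=C(\C)C[C@@H]1O[C@@H]1C2(C)CCCC2(C)C | intermediate
18 | ring A tertiary cation at C10 with O6 as dichloro(methyl)aluminate (not isolated) | COC(=O)/C=C(\C)CC/C=C(\C)C[C@H](O[Al-](C)(Cl)Cl)[C@H]1C(C)(C)CCC[C+]1C | intermediate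
19 | methyl (13E)-6α-hydroxylabda-7,13-dien-15-oate (5S,6S,9S,10R) | COC(=O)/C=C(\C)CC[C@H]1C(C)=C[C@H](O)[C@H]2C(C)(C)CCC[C@]12C | intermediate
20 | (13E)-labda-7,13-diene-6α,15-diol | OC/C=C(\C)CC[C@H]1C(C)=C[C@H](O)[C@H]2C(C)(C)CCC[C@]12C | intermediate
21 | (13R,14R)-13,14-epoxylabd-7-ene-6α,15-diol | OC[C@H]1O[C@]1(C)CC[C@H]2C(C)=C[C@H](O)[C@H]3C(C)(C)CCC[C@]23C | intermediate
22 | (13R,14S)-13,14-epoxy-15-iodolabd-7-en-6α-ol | IC[C@H]1O[C@]1(C)CC[C@H]2C(C)=C[C@H](O)[C@H]3C(C)(C)CCC[C@]23C | intermediate
23 | (13R)-labda-7,14-diene-6α,13-diol | C=C[C@](C)(O)CC[C@H]1C(C)=C[C@H](O)[C@H]2C(C)(C)CCC[C@]12C | intermediate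
24 | (13R)-13-hydroxylabda-7,14-dien-6α-yl butanoate (5S,6S,9S,10R,13R) | C=C[C@](C)(O)CC[C@H]1C(C)=C[C@H](OC(=O)CCC)[C@H]2C(C)(C)CCC[C@]12C | target

**Totals and risks**
Total steps: 15. Longest linear sequence: 13 steps (1, 2, 3, then 6 to 15).

Step 10 (ring enlargement and ring B closure). The activated epoxide or the cation may be diverted: chloride capture, migration of the wrong ring bond, hydride shifts ending in a C6 ketone, or proton loss to a mixture of double-bond isomers. The fallback runs the same events stepwise with known reactions, from diol 14 back to 19. The less hindered C6 hydroxyl is silylated (TBSCl, imidazole, DMF) to methyl (2E,6E,9S,10R)-9-[(tert-butyldimethylsilyl)oxy]-10-hydroxy-3,7-dimethyl-10-(1,2,2-trimethylcyclopentyl)deca-2,6-dienoate F1. The neopentyl-type C5 hydroxyl is mesylated (MsCl, Et3N, CH2Cl2, 0 °C) to methyl (2E,6E,9S,10R)-9-[(tert-butyldimethylsilyl)oxy]-3,7-dimethyl-10-[(methylsulfonyl)oxy]-10-(1,2,2-trimethylcyclopentyl)deca-2,6-dienoate F2. Buffered solvolysis (2,6-lutidine, (CF3)2CHOH, 40 °C), the classical Wagner–Meerwein ring enlargement of a cyclopentylcarbinyl sulfonate, ends in proton loss to methyl (2E,6E,9S)-9-[(tert-butyldimethylsilyl)oxy]-3,7-dimethyl-9-[(1S)-2,6,6-trimethylcyclohex-2-en-1-yl]nona-2,6-dienoate F3 (drawn as the 1(10)-ene; its double-bond isomers lead to the same cation). A separate proton-initiated cyclization of this monocyclic diene (SnCl4, CF3CH2OH, CH2Cl2, −78 °C) closes ring B to methyl (13E)-6α-[(tert-butyldimethylsilyl)oxy]labda-7,13-dien-15-oate F4, and n-Bu4NF in THF gives 19.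

Step 7 (enolate hydroxylation). Oxygen transfer to the hindered enolate may show poor enantiofacial selectivity, and the base may deprotonate the dienoate instead of the ketone. The fallback sets C5 and C6 by a tartrate-controlled kinetic resolution; it sets out from 6 (with 8) and returns at 14. Alcohol 8 is oxidised (MnO2, CH2Cl2) to methyl (2E,6E)-3,7-dimethyl-8-oxoocta-2,6-dienoate F5. Aldol addition of enolate 10 to F5 and dehydration (MsCl, Et3N; DBU) gives methyl (2E,6E,8E)-3,7-dimethyl-10-oxo-10-(1,2,2-trimethylcyclopentyl)deca-2,6,8-trienoate F6. Luche reduction (NaBH4, CeCl3·7H2O, MeOH) gives racemic methyl (2E,6E,8E)-10-hydroxy-3,7-dimethyl-10-(1,2,2-trimethylcyclopentyl)deca-2,6,8-trienoate F7. Sharpless kinetic-resolution epoxidation (Ti(OiPr)4, D-(−)-diisopropyl tartrate, t-BuOOH 0.55 equiv, −20 °C) should convert the wanted enantiomer into the anti-epoxy alcohol methyl (2E,6E)-7-{(2R,3R)-3-[(R)-hydroxy(1,2,2-trimethylcyclopentyl)methyl]oxiran-2-yl}-3-methylocta-2,6-dienoate F8. Palladium-catalysed formate hydrogenolysis of the alkenyl oxirane (Pd2(dba)3·CHCl3, n-Bu3P, HCO2H, Et3N, dioxane) places hydride on the allylic epoxide carbon and gives anti-diol 14.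

Step 15 (final esterification). Acylation of the equatorial C6 hydroxyl, crowded by the C4 α-methyl group, may be slow, and forcing conditions may begin to acylate or ionise the tertiary allylic alcohol. The fallback changes the order, from 22 to 24. The epoxy iodide is acylated first (butyric anhydride, DMAP, pyridine, 0 to 25 °C), with no tertiary alcohol present, to (13R,14S)-13,14-epoxy-15-iodolabd-7-en-6α-yl butanoate F9. Zinc and acetic acid in ethanol then unveil the tertiary allylic alcohol and give 24 directly.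

**Further compounds**
F1 | step 10 | methyl (2E,6E,9S,10R)-9-[(tert-butyldimethylsilyl)oxy]-10-hydroxy-3,7-dimethyl-10-(1,2,2-trimethylcyclopentyl)deca-2,6-dienoate | COC(=O)/C=C(\C)CC/C=C(\C)C[C@H](O[Si](C)(C)C(C)(C)C)[C@H](O)C1(C)CCCC1(C)C
F2 | step 10 | methyl (2E,6E,9S,10R)-9-[(tert-butyldimethylsilyl)oxy]-3,7-dimethyl-10-[(methylsulfonyl)oxy]-10-(1,2,2-trimethylcyclopentyl)deca-2,6-dienoate | COC(=O)/C=C(\C)CC/C=C(\C)C[C@H](O[Si](C)(C)C(C)(C)C)[C@H](OS(C)(=O)=O)C1(C)CCCC1(C)C
F3 | step 10 | methyl (2E,6E,9S)-9-[(tert-butyldimethylsilyl)oxy]-3,7-dimethyl-9-[(1S)-2,6,6-trimethylcyclohex-2-en-1-yl]nona-2,6-dienoate | COC(=O)/C=C(\C)CC/C=C(\C)C[C@H](O[Si](C)(C)C(C)(C)C)[C@H]1C(C)(C)CCC=C1C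
F4 | step 10 | methyl (13E)-6α-[(tert-butyldimethylsilyl)oxy]labda-7,13-dien-15-oate | COC(=O)/C=C(\C)CC[C@H]1C(C)=C[C@H](O[Si](C)(C)C(C)(C)C)[C@H]2C(C)(C)CCC[C@]12C
F5 | step 7 | methyl (2E,6E)-3,7-dimethyl-8-oxoocta-2,6-dienoate | COC(=O)/C=C(\C)CC/C=C(\C)C=O
F6 | step 7 | methyl (2E,6E,8E)-3,7-dimethyl-10-oxo-10-(1,2,2-trimethylcyclopentyl)deca-2,6,8-trienoate | COC(=O)/C=C(\C)CC/C=C(\C)/C=C/C(=O)C1(C)CCCC1(C)C
F7 | step 7 | methyl (2E,6E,8E)-10-hydroxy-3,7-dimethyl-10-(1,2,2-trimethylcyclopentyl)deca-2,6,8-trienoate (racemic carbinol) | COC(=O)/C=C(\C)CC/C=C(\C)/C=C/C(O)C1(C)CCCC1(C)C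
F8 | step 7 | methyl (2E,6E)-7-{(2R,3R)-3-[(R)-hydroxy(1,2,2-trimethylcyclopentyl)methyl]oxiran-2-yl}-3-methylocta-2,6-dienoate | COC(=O)/C=C(\C)CC/C=C(\C)[C@H]1O[C@@H]1[C@H](O)C2(C)CCCC2(C)C
F9 | step 15 | (13R,14S)-13,14-epoxy-15-iodolabd-7-en-6α-yl butanoate | IC[C@H]1O[C@]1(C)CC[C@H]2C(C)=C[C@H](OC(=O)CCC)[C@H]3C(C)(C)CCC[C@]23C
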